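**Retrosynthetic overview**
- The last step frees the two phenols of the 2,4-dimethyl ether of the target (O–CH3 cleavage).
- Key disconnection: the aryl–CH2 bond (C6) and the aryl–acetyl bond (C1) of ring A are cut together. This leads back to 1-iodo-2,4-dimethoxybenzene, (10-bromodecyl)benzene and a masked acetyl anion, joined in one pot by a palladium/norbornene relay (new step).
- (10-Bromodecyl)benzene comes from (dec-9-en-1-yl)benzene by anti-Markovnikov HBr addition. The alkene comes from 10-bromodec-1-ene and phenylmagnesium bromide by sp3–sp2 coupling.
- No ring is formed. Ring A (resorcinol ring) and ring B (phenyl ring) are both bought.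

Assumption: the SMILES holds no stereocentre and no stereogenic double bond. The target is therefore achiral, and the request for a single enantiomer is met as it stands.

**Step 1**
Reactants: 1 10-bromodec-1-ene; 2 phenylmagnesium bromide
Product: 3 (dec-9-en-1-yl)benzene
Conditions: FeCl3 (5 mol %), TMEDA (1.2 equiv), THF, 0 °C, 2 (1.2 equiv) added over 30 min
Reagents that add atoms: none
Why: Iron-catalysed Kumada–Corriu-type coupling of an aryl Grignard reagent with a primary alkyl bromide is fast at 0 °C, TMEDA holds back beta-hydride elimination, and the remote terminal alkene is left alone.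

**Step 2**
Reactants: 3 (dec-9-en-1-yl)benzene
Product: 4 (10-bromodecyl)benzene
Conditions: HBr (g), dibenzoyl peroxide (5 mol %), heptane, 0 °C to rt
Reagents that add atoms: hydrogen bromide, Br
Why: In this Kharasch radical-chain (peroxide-effect) hydrobromination the bromine atom adds to the terminal carbon, the secondary radical takes H from HBr to give the primary bromide, and without Br2 any benzylic hydrogen abstraction is reversible and harmless.

**Step 3**
Reactants: 4 (10-bromodecyl)benzene (1.5 equiv); 5 1-iodo-2,4-dimethoxybenzene (1.0 equiv); 6 tributyl(1-ethoxyvinyl)stannane (1.5 equiv)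
Product: 8 1-[2,4-dimethoxy-6-(10-phenyldecyl)phenyl]ethan-1-one, via enol ether 7 (not isolated)
Conditions: Pd(OAc)2 (5 mol %), P(2-furyl)3 (12 mol %), norbornene (2 equiv), Cs2CO3 (2.5 equiv), MeCN, 90 °C, 18 h; then 1 M HCl, THF, rt
Reagents that add atoms: water, O
Why: Proposed new method: a Catellani-type palladium/norbornene relay closed by Stille transfer of a masked acetyl anion, so that one pot makes both the C6–CH2 bond and the C1–acyl bond; zerovalent palladium inserts into the C–I bond of 5, strained norbornene carbopalladates this aryl species faster than the neutral stannane can transmetalate, carbonate-assisted C–H palladation at the only free ortho position gives a halide-free five-membered palladacycle that cannot react with 6 but takes up primary bromide 4 by SN2-type oxidative addition to tetravalent palladium, aryl–alkyl reductive elimination followed by beta-carbon elimination (driven by the two ortho groups) expels norbornene, and the 2,6-disubstituted divalent arylpalladium halide, now too hindered to re-insert norbornene, is intercepted by 6 (the weak donor P(2-furyl)3 serves both the relay and the tin-to-palladium transfer) to give 7, which aqueous acid hydrolyses to 8; the closest known reaction types are the Catellani ortho-alkylation with Heck or Suzuki termination and the Stille acetylation of simple aryl halides with 6.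

**Step 4**
Reactants: 8 1-[2,4-dimethoxy-6-(10-phenyldecyl)phenyl]ethan-1-one
Product: 10 1-[2,4-dihydroxy-6-(10-phenyldecyl)phenyl]ethan-1-one, via bis(dibromoboryl) ether 9 (not isolated)
Conditions: BBr3 (4 equiv), CH2Cl2, −78 °C to rt, 16 h; then ice/H2O
Reagents that add atoms: none
Why: In this Lewis-acid aryl methyl ether cleavage boron binds each methoxy oxygen (the ortho one helped by chelation to the ketone), bromide removes the methyl group by SN2 attack, and water hydrolyses 9 to the free resorcinol, while ketone, chain and phenyl ring are inert and no stereocentre is involved.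

**Compound list**
1 | 10-bromodec-1-ene | C=CCCCCCCCCBr | starting material
2 | phenylmagnesium bromide | Br[Mg]c1ccccc1 | starting material
3 | (dec-9-en-1-yl)benzene | C=CCCCCCCCCc1ccccc1 | intermediate
4 | (10-bromodecyl)benzene | BrCCCCCCCCCCc1ccccc1 | intermediate
5 | 1-iodo-2,4-dimethoxybenzene | COc1ccc(I)c(OC)c1 | starting material
6 | tributyl(1-ethoxyvinyl)stannane | CCCC[Sn](CCCC)(CCCC)C(=C)OCC | starting material
7 | 2-(1-ethoxyethenyl)-1,5-dimethoxy-3-(10-phenyldecyl)benzene | C=C(OCC)c1c(OC)cc(OC)cc1CCCCCCCCCCc1ccccc1 | intermediate
8 | 1-[2,4-dimethoxy-6-(10-phenyldecyl)phenyl]ethan-1-one | CC(=O)c1c(OC)cc(OC)cc1CCCCCCCCCCc1ccccc1 | intermediate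
9 | 1-[2,4-bis(dibromoboryloxy)-6-(10-phenyldecyl)phenyl]ethan-1-one | CC(=O)c1c(OB(Br)Br)cc(OB(Br)Br)cc1CCCCCCCCCCc1ccccc1 | intermediate
10 | 1-[2,4-dihydroxy-6-(10-phenyldecyl)phenyl]ethan-1-one (achiral) | CC(=O)c1c(O)cc(O)cc1CCCCCCCCCCc1ccccc1 | target

**Total step count:** 4. **Longest linear sequence:** 4 (steps 1, 2, 3, 4).

**Three steps most likely to fail**

**Step 3 (proposed new step).**
- Risks: direct Stille coupling of 5 before norbornene insertion, which would give 2,4-dimethoxyacetophenone after hydrolysis. Other risks are norbornene-containing side products and slow tin-to-palladium transfer at the hindered aryl species, ending in protodepalladation.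
- Fallback with known chemistry: it sets out from 4 and comes back at 8. Bromide 4 is coupled with commercial 3,5-dimethoxyphenylmagnesium chloride (FeCl3, TMEDA, THF, 0 °C) to give 1,3-dimethoxy-5-(10-phenyldecyl)benzene F1. Friedel–Crafts acetylation (AcCl, SnCl4, CH2Cl2, 0 °C) then takes place para to one methoxy group and next to the chain. This is the usual site for 5-alkylresorcinol dimethyl ethers, and it gives 8.

**Step 4.**
- Risks: the para methyl ether may resist, so the reaction stops at the 2-hydroxy-4-methoxy ketone. The electron-rich methyl ketone may also lose its acetyl group or condense under the strong Lewis acid.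
- Fallback: it sets out from 3 and comes back at 10. It avoids methyl ethers altogether and brings in the acetyl group last.
  - Hydroboration of 3 with 9-BBN (THF, rt) gives 9-(10-phenyldecyl)-9-borabicyclo[3.3.1]nonane F2.
  - F2 is used directly in a B-alkyl Suzuki–Miyaura coupling with commercial 1,3-bis(benzyloxy)-5-bromobenzene (PdCl2(dppf), K3PO4, THF/DMF/H2O, 65 °C) to give 1,3-bis(benzyloxy)-5-(10-phenyldecyl)benzene F3.
  - Hydrogenolysis (H2, 10 % Pd/C, EtOAc/EtOH, rt) gives 5-(10-phenyldecyl)benzene-1,3-diol F4.
  - Nencki-type C-acylation (AcOH, BF3·OEt2, 85 °C) at the position ortho to one hydroxyl, para to the other and next to the chain gives 10. This regiochemistry is known for orcinol and olivetol. The minor 2-acyl isomer is removed by chromatography.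

**Step 2.**
- Risk: competing ionic Markovnikov addition would give the secondary bromide, which is hard to separate from 4.
- Fallback: it sets out from 3 and comes back at 4. Hydroboration with BH3·SMe2 (THF, 0 °C) gives tris(10-phenyldecyl)borane F5. Oxidation in the same flask (H2O2, NaOH) gives 10-phenyldecan-1-ol F6, which is easily purified from the small amount of secondary alcohol. Appel bromination (CBr4, PPh3, CH2Cl2, 0 °C) then gives 4.

**Further compounds**
F1 | step 3 | 1,3-dimethoxy-5-(10-phenyldecyl)benzene | COc1cc(OC)cc(CCCCCCCCCCc2ccccc2)c1
F2 | step 4 | 9-(10-phenyldecyl)-9-borabicyclo[3.3.1]nonane | c1ccccc1CCCCCCCCCCB1C2CCCC1CCC2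
F3 | step 4 | 1,3-bis(benzyloxy)-5-(10-phenyldecyl)benzene | C(Oc1cc(OCc2ccccc2)cc(CCCCCCCCCCc2ccccc2)c1)c1ccccc1
F4 | step 4 | 5-(10-phenyldecyl)benzene-1,3-diol | Oc1cc(O)cc(CCCCCCCCCCc2ccccc2)c1
F5 | step 2 | tris(10-phenyldecyl)borane | B(CCCCCCCCCCc1ccccc1)(CCCCCCCCCCc1ccccc1)CCCCCCCCCCc1ccccc1
F6 | step 2 | 10-phenyldecan-1-ol | OCCCCCCCCCCc1ccccc1
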